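**Retrosynthetic overview**

1. The target is the all-trans (exo) [4+2] adduct of an (E)-chalcone and a (2S)-flavanone that carries an (E)-1-aryl-3-alkylbuta-1,3-diene at C6. Cyclohexene numbering used throughout: C1 bears the 4-methylpent-3-enyl chain, C2 is the olefinic CH, C3 bears the chromanone, C4 the aroyl group, C5 the 2,4-dihydroxyphenyl group, C6 is CH2.
2. Enabling feature: the C1=C2 double bond lies between C3 and the trans C4-aroyl/C5-aryl pair, a Diels–Alder retron (bonds C3–C4 and C5–C6). C6, C1, C2, C3 and the side chain are the intact ten-carbon skeleton of β-myrcene, joined to flavanone C6 by a Heck reaction.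
3. The aroyl ring of the target has no ortho hydroxyl, so a temporary 2'-OH is built into the chalcone to let it chelate a chiral borate. It is removed afterwards through the aryl triflate; because it is removed, a prenyl group on either side of the 4'-oxygen would converge on the same target.
4. Ring order: the four benzene rings are bought; the pyranone ring (ring C of the flavanone) is closed by oxa-Michael addition and its C2 centre secured by kinetic resolution; the cyclohexene ring is closed last.
5. All phenols are acetates at the cycloaddition stage, so that only a near-neutral deacetylation follows the deoxygenation.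

Key step: step 14

Assumption (sense of induction): the (S)-VANOL borate is taken to leave the Cα-si/Cβ-si face of the chelated chalcone open; if the adduct of opposite absolute configuration forms, (R)-VANOL is used with nothing else changed.

**Route**

Step 1
Reactants: 1 2,4-dihydroxybenzaldehyde
Product: 2 2,4-bis(methoxymethoxy)benzaldehyde
Conditions: MOMCl (2.5 equiv), K2CO3, acetone, 0 °C to reflux
Reagents that add atoms: chloromethyl methyl ether, COCCl
Why: Williamson O-alkylation of both phenoxides should give the base-stable bis-MOM aldehyde needed for both Claisen–Schmidt condensations; no stereocentre is involved.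

Step 2
Reactants: 3 2',4',6'-trihydroxyacetophenone
Product: 4 1-[2,6-dihydroxy-4-(methoxymethoxy)phenyl]ethan-1-one
Conditions: MOMCl (1.05 equiv), K2CO3 (1.1 equiv), acetone, 0 °C to rt
Reagents that add atoms: chloromethyl methyl ether, COCCl
Why: The 4-OH, para to the acetyl group and not hydrogen-bonded, is the most acidic and should be alkylated first (selective mono-O-alkylation), leaving the two chelated ortho hydroxyls free.

Step 3
Reactants: 4 1-[2,6-dihydroxy-4-(methoxymethoxy)phenyl]ethan-1-one; 2 2,4-bis(methoxymethoxy)benzaldehyde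
Product: 6 rac-5-hydroxy-7-(methoxymethoxy)-2-[2,4-bis(methoxymethoxy)phenyl]chroman-4-one, via chalcone 5 (not isolated)
Conditions: KOH (50% aq.), EtOH, rt; AcOH to pH 6; then NaOAc (cat.), EtOH, reflux
Reagents that add atoms: none
Why: Claisen–Schmidt aldol condensation should give the 2',6'-dihydroxychalcone, which closes readily by 6-endo oxa-Michael addition of either equivalent ortho OH to the 5-hydroxyflavanone; C2 is formed racemic.

Step 4
Reactants: 6 rac-5-hydroxy-7-(methoxymethoxy)-2-[2,4-bis(methoxymethoxy)phenyl]chroman-4-one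
Product: 7 (2S)-5-hydroxy-7-(methoxymethoxy)-2-[2,4-bis(methoxymethoxy)phenyl]chroman-4-one
Conditions: RuCl(p-cymene)[(R,R)-TsDPEN] (2 mol%), HCO2H/Et3N (5:2), EtOAc, rt, stopped at about 55% conversion
Reagents that add atoms: none
Why: Noyori–Ikariya asymmetric transfer hydrogenation run as a kinetic resolution: the (R,R)-catalyst should reduce the (2R)-ketone to the cis-(2R,4R)-flavan-4-ol and leave the (2S)-flavanone, which is separated by chromatography.

Step 5
Reactants: 7 (2S)-5-hydroxy-7-(methoxymethoxy)-2-[2,4-bis(methoxymethoxy)phenyl]chroman-4-one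
Product: 8 (2S)-5-hydroxy-6-iodo-7-(methoxymethoxy)-2-[2,4-bis(methoxymethoxy)phenyl]chroman-4-one
Conditions: BnMe3N ICl2 (1.05 equiv), CaCO3, CH2Cl2/MeOH, rt
Reagents that add atoms: benzyltrimethylammonium dichloroiodate, C[N+](C)(C)Cc1ccccc1.Cl[I-]Cl
Why: Electrophilic aromatic iodination directed ortho to the free, chelated 5-OH should occur at C6, as in the known 6-iodination of 5-hydroxy-7-alkoxyflavonoids with this reagent, while the aryl ethers of the other ring do not react without a Lewis acid.

Step 6
Reactants: 8 (2S)-5-hydroxy-6-iodo-7-(methoxymethoxy)-2-[2,4-bis(methoxymethoxy)phenyl]chroman-4-one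
Product: 9 (2S)-2-(2,4-dihydroxyphenyl)-5,7-dihydroxy-6-iodochroman-4-one
Conditions: HCl (1 M in MeOH), rt
Reagents that add atoms: none
Why: Acid-catalysed acetal exchange with methanol should remove the three MOM groups at a stage where no alkene is present, and C2 is not affected under these mild conditions.

Step 7
Reactants: 9 (2S)-2-(2,4-dihydroxyphenyl)-5,7-dihydroxy-6-iodochroman-4-one
Product: 10 (2S)-2-(2,4-diacetoxyphenyl)-6-iodo-4-oxochroman-5,7-diyl diacetate
Conditions: Ac2O, pyridine, DMAP (cat.), CH2Cl2, rt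
Reagents that add atoms: acetic anhydride, CC(=O)OC(C)=O
Why: Nucleophile-catalysed O-acylation should convert all four phenols, the chelated 5-OH included, into acetates, which later keep the flavanone carbonyl from binding boron and keep an ortho phenoxide from capturing the allylpalladium intermediate of step 8.

Step 8
Reactants: 10 (2S)-2-(2,4-diacetoxyphenyl)-6-iodo-4-oxochroman-5,7-diyl diacetate; 11 β-myrcene (7-methyl-3-methylideneocta-1,6-diene, 4 equiv)
Product: 12 (2S)-2-(2,4-diacetoxyphenyl)-6-[(1E)-7-methyl-3-methylideneocta-1,6-dien-1-yl]-4-oxochroman-5,7-diyl diacetate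
Conditions: Pd(OAc)2 (10 mol%), n-Bu4NCl, KOAc, DMF, 70 °C
Reagents that add atoms: none
Why: Mizoroki–Heck arylation of a 1,3-diene under ligand-free phase-transfer conditions: the arylpalladium species should add to the unsubstituted vinyl terminus of myrcene, and syn β-hydride elimination from the benzylic position of the allylpalladium intermediate gives the conjugated (E)-1-aryl diene, the weakly basic acetate sparing the aryl acetates and C2.

Step 9
Reactants: 13 1-(5-bromo-2,4-dihydroxyphenyl)ethan-1-one
Product: 14 1-[5-bromo-2-hydroxy-4-(methoxymethoxy)phenyl]ethan-1-one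
Conditions: MOMCl (1.1 equiv), K2CO3, acetone, rt
Reagents that add atoms: chloromethyl methyl ether, COCCl
Why: Selective O-alkylation of the 4-OH is expected because the 2-OH is deactivated by its hydrogen bond to the acetyl group.

Step 10
Reactants: 14 1-[5-bromo-2-hydroxy-4-(methoxymethoxy)phenyl]ethan-1-one
Product: 15 1-[2-hydroxy-4-(methoxymethoxy)-5-(3-methylbut-2-en-1-yl)phenyl]ethan-1-one
Conditions: tributyl(3-methylbut-2-en-1-yl)stannane, Pd(PPh3)4 (5 mol%), DMF, 100 °C
Reagents that add atoms: tributyl(3-methylbut-2-en-1-yl)stannane, CCCC[Sn](CCCC)(CCCC)CC=C(C)C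
Why: Stille cross-coupling should install the prenyl group with C–C bond formation at the less hindered allyl terminus (linear product), and the chelated phenol is tolerated.

Step 11
Reactants: 15 1-[2-hydroxy-4-(methoxymethoxy)-5-(3-methylbut-2-en-1-yl)phenyl]ethan-1-one; 2 2,4-bis(methoxymethoxy)benzaldehyde
Product: 16 (2E)-1-[2-hydroxy-4-(methoxymethoxy)-5-(3-methylbut-2-en-1-yl)phenyl]-3-[2,4-bis(methoxymethoxy)phenyl]prop-2-en-1-one
Conditions: KOH (50% aq.), EtOH, rt; then dilute HCl to pH 5
Reagents that add atoms: none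
Why: Claisen–Schmidt aldol condensation followed by E1cB dehydration should give the thermodynamically favoured (E)-enone.

Step 12
Reactants: 16 (2E)-1-[2-hydroxy-4-(methoxymethoxy)-5-(3-methylbut-2-en-1-yl)phenyl]-3-[2,4-bis(methoxymethoxy)phenyl]prop-2-en-1-one
Product: 17 (2E)-1-[2,4-dihydroxy-5-(3-methylbut-2-en-1-yl)phenyl]-3-(2,4-dihydroxyphenyl)prop-2-en-1-one
Conditions: HCl (1 M in MeOH), rt
Reagents that add atoms: none
Why: Acid-catalysed acetal exchange should remove the three MOM groups, dilute acid at rt being chosen so that neither chroman formation at the ortho-prenyl phenol nor flavanone closure competes.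

Step 13
Reactants: 17 (2E)-1-[2,4-dihydroxy-5-(3-methylbut-2-en-1-yl)phenyl]-3-(2,4-dihydroxyphenyl)prop-2-en-1-one
Product: 18 4-{(1E)-3-[4-acetoxy-2-hydroxy-5-(3-methylbut-2-en-1-yl)phenyl]-3-oxoprop-1-en-1-yl}-1,3-phenylene diacetate
Conditions: Ac2O (3.3 equiv), pyridine, CH2Cl2, 0 °C
Reagents that add atoms: acetic anhydride, CC(=O)OC(C)=O
Why: O-acylation should take the three non-chelated phenols and leave the carbonyl-bound 2'-OH free for boron, while the acetates make the enone a more electron-poor dienophile.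

Step 14
Reactants: 12 (2S)-2-(2,4-diacetoxyphenyl)-6-[(1E)-7-methyl-3-methylideneocta-1,6-dien-1-yl]-4-oxochroman-5,7-diyl diacetate (1.0 equiv); 18 4-{(1E)-3-[4-acetoxy-2-hydroxy-5-(3-methylbut-2-en-1-yl)phenyl]-3-oxoprop-1-en-1-yl}-1,3-phenylene diacetate (1.3 equiv)
Product: 19 all-trans cycloadduct, cyclohexene (3R,4R,5S), chromanone (2S): C3 bears the (2S)-5,7-diacetoxy-2-(2,4-diacetoxyphenyl)-4-oxochroman-6-yl group, C4 the 4-acetoxy-2-hydroxy-5-(3-methylbut-2-en-1-yl)benzoyl group, C5 the 2,4-diacetoxyphenyl group, C1 the 4-methylpent-3-en-1-yl chain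
Conditions: B(OPh)3 (30 mol%), (S)-VANOL [(S)-3,3'-diphenyl-2,2'-binaphthalene-1,1'-diol] (30 mol%), 4 Å molecular sieves, PhCF3, rt to 45 °C
Reagents that add atoms: none
Why: The free 2'-OH and the carbonyl oxygen of 18 displace phenoxide from the VANOL borate to give a tetracoordinate boron chelate that lowers the enone LUMO, and this complex undergoes a concerted, asynchronous normal-demand [4+2] cycloaddition with diene 12 in which the C5–C6 bond leads (largest diene HOMO coefficient at the CH2 terminus, largest dienophile LUMO coefficient at the β-carbon), which also fixes the regiochemistry. The closest known reaction type is the chiral borate-promoted Diels–Alder reaction of 2'-hydroxychalcones with 1-aryl-3-alkylbutadienes used for prenylflavonoid-type adducts. The cyclohexene ring is closed by intermolecular [4+2] cycloaddition (bonds C3–C4 and C5–C6, suprafacial on both partners), so the E geometry of the chalcone becomes the C4/C5 trans relation. C3 is set relative to C4 by an exo transition state (chelated aroyl group turned away from the diene), expected to be favoured because the bulky borate-bound aroyl group avoids the di-ortho-substituted aryl group at the diene terminus, which gives the all-trans ring; the absolute configuration (3R,4R,5S) follows from attack of the diene on the Cα-si/Cβ-si face of the chalcone left open by the ligand, the remote (2S) centre being a spectator. The step needs chemoselectivity for the conjugated diene over the isolated trisubstituted alkenes (secured by their lack of conjugation), binding of boron at the chalcone only (secured by acetylation of the flavanone 5-OH), exo over endo selectivity and facial selectivity; a minor endo adduct, if formed, is removed by chromatography.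

Step 15
Reactants: 19 all-trans cycloadduct with free 2'-OH
Product: 20 aryl triflate of 19: C4 now bears the 4-acetoxy-5-(3-methylbut-2-en-1-yl)-2-(trifluoromethylsulfonyloxy)benzoyl group, all else as in 19, (3R,4R,5S), (2S)
Conditions: Tf2O (1.3 equiv), pyridine, CH2Cl2, −20 to 0 °C
Reagents that add atoms: trifluoromethanesulfonic anhydride, O=S(=O)(OS(=O)(=O)C(F)(F)F)C(F)(F)F
Why: O-sulfonylation of the only free phenol should be fast at low temperature, where the acetates and the α-stereocentre of the ketone are not touched.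

Step 16
Reactants: 20 aryl triflate
Product: 21 heptaacetate of the target: C4 bears the 4-acetoxy-3-(3-methylbut-2-en-1-yl)benzoyl group, C3 the (2S)-5,7-diacetoxy-2-(2,4-diacetoxyphenyl)-4-oxochroman-6-yl group, C5 the 2,4-diacetoxyphenyl group, (3R,4R,5S), (2S)
Conditions: Pd(OAc)2 (10 mol%), dppf (12 mol%), HCO2H (3 equiv), Et3N (4 equiv), DMF, 60 °C
Reagents that add atoms: none
Why: Palladium-catalysed transfer hydrogenolysis of an aryl triflate (oxidative addition of zerovalent palladium, formate exchange, decarboxylation to the hydride, reductive elimination) should remove the temporary oxygen without reducing the alkenes, and C4 stays in its thermodynamically favoured all-equatorial configuration.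

Step 17
Reactants: 21 heptaacetate of the target
Product: 22 CNP0235243.2, (2S)-2-(2,4-dihydroxyphenyl)-5,7-dihydroxy-6-{(3R,4R,5S)-5-(2,4-dihydroxyphenyl)-4-[4-hydroxy-3-(3-methylbut-2-en-1-yl)benzoyl]-1-(4-methylpent-3-en-1-yl)cyclohex-1-en-3-yl}chroman-4-one (cyclohexene numbered as in the overview)
Conditions: NH4OAc (excess), MeOH/H2O (4:1), rt to 35 °C
Reagents that add atoms: none
Why: Near-neutral methanolysis of aryl acetates should free all seven phenols while avoiding both acid (cyclisation of phenols onto the prenyl and cyclohexene double bonds) and strong base (retro-oxa-Michael opening at C2).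

**Compound list**

1 | 2,4-dihydroxybenzaldehyde | O=Cc1ccc(O)cc1O | starting material
2 | 2,4-bis(methoxymethoxy)benzaldehyde | O=Cc1ccc(OCOC)cc1OCOC | intermediate
3 | 2',4',6'-trihydroxyacetophenone | CC(=O)c1c(O)cc(O)cc1O | starting material
4 | 1-[2,6-dihydroxy-4-(methoxymethoxy)phenyl]ethan-1-one | CC(=O)c1c(O)cc(OCOC)cc1O | intermediate
5 | (2E)-1-[2,6-dihydroxy-4-(methoxymethoxy)phenyl]-3-[2,4-bis(methoxymethoxy)phenyl]prop-2-en-1-one (not isolated) | O=C(/C=C/c1ccc(OCOC)cc1OCOC)c1c(O)cc(OCOC)cc1O | intermediate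
6 | rac-5-hydroxy-7-(methoxymethoxy)-2-[2,4-bis(methoxymethoxy)phenyl]chroman-4-one | O=C1CC(c2ccc(OCOC)cc2OCOC)Oc2cc(OCOC)cc(O)c21 | intermediate
7 | (2S)-5-hydroxy-7-(methoxymethoxy)-2-[2,4-bis(methoxymethoxy)phenyl]chroman-4-one | O=C1C[C@@H](c2ccc(OCOC)cc2OCOC)Oc2cc(OCOC)cc(O)c21 | intermediate
8 | (2S)-5-hydroxy-6-iodo-7-(methoxymethoxy)-2-[2,4-bis(methoxymethoxy)phenyl]chroman-4-one | O=C1C[C@@H](c2ccc(OCOC)cc2OCOC)Oc2cc(OCOC)c(I)c(O)c21 | intermediate
9 | (2S)-2-(2,4-dihydroxyphenyl)-5,7-dihydroxy-6-iodochroman-4-one | O=C1C[C@@H](c2ccc(O)cc2O)Oc2cc(O)c(I)c(O)c21 | intermediate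
10 | (2S)-2-(2,4-diacetoxyphenyl)-6-iodo-4-oxochroman-5,7-diyl diacetate | O=C1C[C@@H](c2ccc(OC(C)=O)cc2OC(C)=O)Oc2cc(OC(C)=O)c(I)c(OC(C)=O)c21 | intermediate
11 | β-myrcene (7-methyl-3-methylideneocta-1,6-diene) | C=CC(=C)CCC=C(C)C | starting material
12 | (2S)-2-(2,4-diacetoxyphenyl)-6-[(1E)-7-methyl-3-methylideneocta-1,6-dien-1-yl]-4-oxochroman-5,7-diyl diacetate | O=C1C[C@@H](c2ccc(OC(C)=O)cc2OC(C)=O)Oc2cc(OC(C)=O)c(/C=C/C(=C)CCC=C(C)C)c(OC(C)=O)c21 | intermediate
13 | 1-(5-bromo-2,4-dihydroxyphenyl)ethan-1-one | CC(=O)c1cc(Br)c(O)cc1O | starting material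
14 | 1-[5-bromo-2-hydroxy-4-(methoxymethoxy)phenyl]ethan-1-one | CC(=O)c1cc(Br)c(OCOC)cc1O | intermediate
15 | 1-[2-hydroxy-4-(methoxymethoxy)-5-(3-methylbut-2-en-1-yl)phenyl]ethan-1-one | CC(=O)c1cc(CC=C(C)C)c(OCOC)cc1O | intermediate
16 | (2E)-1-[2-hydroxy-4-(methoxymethoxy)-5-(3-methylbut-2-en-1-yl)phenyl]-3-[2,4-bis(methoxymethoxy)phenyl]prop-2-en-1-one | O=C(/C=C/c1ccc(OCOC)cc1OCOC)c1cc(CC=C(C)C)c(OCOC)cc1O | intermediate
17 | (2E)-1-[2,4-dihydroxy-5-(3-methylbut-2-en-1-yl)phenyl]-3-(2,4-dihydroxyphenyl)prop-2-en-1-one | O=C(/C=C/c1ccc(O)cc1O)c1cc(CC=C(C)C)c(O)cc1O | intermediate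
18 | 4-{(1E)-3-[4-acetoxy-2-hydroxy-5-(3-methylbut-2-en-1-yl)phenyl]-3-oxoprop-1-en-1-yl}-1,3-phenylene diacetate | O=C(/C=C/c1ccc(OC(C)=O)cc1OC(C)=O)c1cc(CC=C(C)C)c(OC(C)=O)cc1O | intermediate
19 | all-trans cycloadduct, cyclohexene (3R,4R,5S), chromanone (2S), free 2'-OH on the aroyl ring, seven acetates | CC(C)=CCCC1=C[C@@H](c2c(OC(C)=O)cc3c(c2OC(C)=O)C(=O)C[C@@H](c2ccc(OC(C)=O)cc2OC(C)=O)O3)[C@H](C(=O)c2c(O)cc(OC(C)=O)c(CC=C(C)C)c2)[C@@H](c2ccc(OC(C)=O)cc2OC(C)=O)C1 | intermediate
20 | 2'-O-triflate of 19, (3R,4R,5S), (2S) | CC(C)=CCCC1=C[C@@H](c2c(OC(C)=O)cc3c(c2OC(C)=O)C(=O)C[C@@H](c2ccc(OC(C)=O)cc2OC(C)=O)O3)[C@H](C(=O)c2c(OS(=O)(=O)C(F)(F)F)cc(OC(C)=O)c(CC=C(C)C)c2)[C@@H](c2ccc(OC(C)=O)cc2OC(C)=O)C1 | intermediate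
21 | heptaacetate of the target, (3R,4R,5S), (2S) | CC(C)=CCCC1=C[C@@H](c2c(OC(C)=O)cc3c(c2OC(C)=O)C(=O)C[C@@H](c2ccc(OC(C)=O)cc2OC(C)=O)O3)[C@H](C(=O)c2ccc(OC(C)=O)c(CC=C(C)C)c2)[C@@H](c2ccc(OC(C)=O)cc2OC(C)=O)C1 | intermediate
22 | CNP0235243.2, (2S)-chromanone, cyclohexene (3R,4R,5S) | CC(C)=CCCC1=C[C@@H](c2c(O)cc3c(c2O)C(=O)C[C@@H](c2ccc(O)cc2O)O3)[C@H](C(=O)c2ccc(O)c(CC=C(C)C)c2)[C@@H](c2ccc(O)cc2O)C1 | target

**Step count and risks**

Total step count: 17. Longest linear sequence: 11 steps (steps 2, 3, 4, 5, 6, 7, 8, 14, 15, 16, 17).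

Steps most likely to fail:

1. Step 14. Turnover may be slow because the adduct is itself a chelating ortho-hydroxyaryl ketone and the diene terminus is crowded; exo selectivity may erode; the facial selectivity may be lower than hoped. Fallback: catalyst control is given up and the resident (2S) centre is used instead. The fallback sets out from 12 and 18, which are combined with a stoichiometric achiral borate (B(OPh)3 and 2,2'-biphenol, PhCF3, 40 °C) or simply heated in toluene in a sealed tube. Because 12 is a single enantiomer, the two exo adducts are diastereomers, namely 19 and the (3S,4S,5R),(2S) all-trans cycloadduct F1. They are separated by preparative HPLC, and the route is rejoined at 19.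

2. Step 8. The allylpalladium intermediate may be captured by acetate or by a phenoxide set free through acetate loss (dihydrobenzofuran annulation), insertion may occur at the other diene terminus, or insertion at the di-ortho-substituted arylpalladium species may be too slow. Fallback: the dienyl unit is brought in preformed by Suzuki–Miyaura coupling. 6-Methylhept-5-en-2-one is converted by kinetic enolisation (LDA, THF, −78 °C; PhNTf2) into 6-methylhepta-1,5-dien-2-yl trifluoromethanesulfonate F2. Sonogashira coupling with ethynyltrimethylsilane (PdCl2(PPh3)2, CuI, Et3N) gives trimethyl(7-methyl-3-methylideneoct-6-en-1-yn-1-yl)silane F3, and K2CO3 in MeOH gives 7-methyl-3-methylideneoct-6-en-1-yne F4. Hydroboration of the alkyne with pinacolborane (Cp2ZrHCl cat.) gives 4,4,5,5-tetramethyl-2-[(1E)-7-methyl-3-methylideneocta-1,6-dien-1-yl]-1,3,2-dioxaborolane F5. The fallback sets out from 10, which is coupled with this boronate under anhydrous conditions that spare the acetates (Pd(PPh3)4, CsF, DME, 60 °C), and it returns to the route at 12.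

3. Step 4. The hydrogen-bonded 5-hydroxy ketone may be reduced slowly and with a low selectivity factor, so that both enantiomers are consumed at similar rates; at best half of the material is used. Fallback: the C2 centre is set by catalytic asymmetric conjugate arylation instead of resolution. The fallback sets out from 4, which with N,N-dimethylformamide dimethyl acetal (toluene, 90 °C) gives (2E)-1-[2,6-dihydroxy-4-(methoxymethoxy)phenyl]-3-(dimethylamino)prop-2-en-1-one F6; mild acid (PPTS, toluene, 80 °C) closes it to 5-hydroxy-7-(methoxymethoxy)-4H-chromen-4-one F7. 4-Bromoresorcinol with MOMCl and K2CO3 gives 1-bromo-2,4-bis(methoxymethoxy)benzene F8, and n-BuLi, then B(OiPr)3 and aqueous work-up give [2,4-bis(methoxymethoxy)phenyl]boronic acid F9. Rhodium-catalysed asymmetric 1,4-addition of the boronic acid to the chromone ([RhOH(cod)]2, an electron-poor chiral biaryl bisphosphine of the MeO-BIPHEP family in the enantiomeric form that delivers the (2S) product, toluene/H2O, rt to 40 °C) returns to the route at 7.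

**Further compounds**

F1 | step 14 | (3S,4S,5R),(2S) all-trans cycloadduct, diastereomer of 19 | CC(C)=CCCC1=C[C@H](c2c(OC(C)=O)cc3c(c2OC(C)=O)C(=O)C[C@@H](c2ccc(OC(C)=O)cc2OC(C)=O)O3)[C@@H](C(=O)c2c(O)cc(OC(C)=O)c(CC=C(C)C)c2)[C@H](c2ccc(OC(C)=O)cc2OC(C)=O)C1
F2 | step 8 | 6-methylhepta-1,5-dien-2-yl trifluoromethanesulfonate | C=C(OS(=O)(=O)C(F)(F)F)CCC=C(C)C
F3 | step 8 | trimethyl(7-methyl-3-methylideneoct-6-en-1-yn-1-yl)silane | C[Si](C)(C)C#CC(=C)CCC=C(C)C
F4 | step 8 | 7-methyl-3-methylideneoct-6-en-1-yne | C#CC(=C)CCC=C(C)C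
F5 | step 8 | 4,4,5,5-tetramethyl-2-[(1E)-7-methyl-3-methylideneocta-1,6-dien-1-yl]-1,3,2-dioxaborolane | CC(C)=CCCC(=C)/C=C/B1OC(C)(C)C(C)(C)O1
F6 | step 4 | (2E)-1-[2,6-dihydroxy-4-(methoxymethoxy)phenyl]-3-(dimethylamino)prop-2-en-1-one | CN(C)/C=C/C(=O)c1c(O)cc(OCOC)cc1O
F7 | step 4 | 5-hydroxy-7-(methoxymethoxy)-4H-chromen-4-one | O=c1ccoc2cc(OCOC)cc(O)c12
F8 | step 4 | 1-bromo-2,4-bis(methoxymethoxy)benzene | COCOc1ccc(Br)c(OCOC)c1
F9 | step 4 | [2,4-bis(methoxymethoxy)phenyl]boronic acid | COCOc1ccc(B(O)O)c(OCOC)c1
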